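A racemate cannot gain an excess if the single-handed free catalyst takes both mirror images equally fast, so that case is the zero of my scale. I measure this flask from it by the selectivity factor, the logarithm of how far left-handed substrate has fallen from its charge divided by the same logarithm for right-handed substrate; what sits on the catalyst counts as lost, and the symmetric case gives 1.

common to all: left-handed substrate 0.10 M; right-handed substrate 0.10 M; free catalyst 10 mol%

|  | partner | remark | time |
|---|---|---|---|
| east | 3 equiv | the very flask that is asked about, followed so far |  |
| flask | 3.00 equiv |  | 6.0 min |

east run (percent of the left-handed substrate and right-handed substrate together charged)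

| time / s | right-handed substrate / % | left-handed substrate / % | left-handed product / % |
|---|---|---|---|
| 10.0 | 46.1 | 42.1 | 5.8 |
| 15.0 | 47.2 | 39.6 | 8.6 |
| 30.0 | 45.0 | 32.9 | 16.5 |
| 60.0 | 40.8 | 19.1 | 26.7 |
| 120 | 35.5 | 9.3 | 39.4 |

(scatter of a reading: 1 percentage point)

- whether the excess of right-handed substrate over left-handed substrate among what is left of the two reaches 90% by 6.0 min (yes / no)
- the highest excess of right-handed substrate over left-handed substrate among what is left of the two up to 6.0 min

- free catalyst is single-handed; left-handed substrate and right-handed substrate are mirror images of each other, charged as a racemate, each of them at the stated concentration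
- the numbers in the tables scatter by 1 percentage point (one standard deviation)
- what may be going on: free catalyst + left-handed substrate <-> catalyst intermediate A; free catalyst + right-handed substrate <-> catalyst intermediate B; partner + catalyst intermediate A -> free catalyst + left-handed product; partner + catalyst intermediate B -> free catalyst + right-handed product; partner -> decomposition product

The east run, which is this flask followed so far, reads 4.91 at 120 s. An excess of 90% means a ratio of right-handed to left-handed substrate of 19.0. If the factor holds, that ratio comes when right-handed substrate stands at 23.6% of the joint charge, whatever the clock says.

The readings of the east run give the ladder of this flask: the first reading gives the uptake, and the last two give the half-lives on the pseudo-first-order view: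

| Rung | Time | This flask there |
|---|---|---|
| Uptake on the catalyst | by 10.0 s | 6 percentage points unread, as intermediates and right-handed product |
| Half-life, left-handed substrate | 57.8 s | 6.23 half-lives fit into the allowed time |
| Half-life, right-handed substrate | 4.98 min | 1.20 half-lives fit |

Running both slopes on to 6.0 min gives my estimate of 0.523% left-handed and 20.3% right-handed substrate. The right-handed figure lies lower than the 23.6% required, so I say yes, with a top of 95.0%.

The forecast says yes with a top of 93%, less than mine, and holds that “The excess rises monotonically”.

The flask answers yes, with a top of 97.5%.

    free catalyst + left-handed substrate ⇌ catalyst intermediate A (K = 20.0 M⁻¹, k = 48.0 M⁻¹ s⁻¹)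
    free catalyst + right-handed substrate ⇌ catalyst intermediate B (K = 10.0 M⁻¹, k = 14.0 M⁻¹ s⁻¹)
    partner + catalyst intermediate A → free catalyst + left-handed product (k = 0.890 M⁻¹ s⁻¹)
    partner + catalyst intermediate B → free catalyst + right-handed product (k = 0.300 M⁻¹ s⁻¹)
    partner → decomposition product (k = 4.00 × 10⁻⁵ s⁻¹)

It reaches 90% at 4.09 min with 24.9% of right-handed substrate left, where my rule said 23.6%. Used once more, the factor turns the 0.229% of left-handed substrate at 6.00 min into 16.7% of right-handed substrate, and the flask holds 18.1%.

(The readings were computed from invented constants; scatter was added.)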